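**Plan**

- Retrosynthesis: the C15–C5′ bond is cut first (butenolide as a 2-silyloxyfuran, C15 as an aldehyde). Then the C18–O bond is cut, back through an 18,6α-lactone and a 6α,18-ether to the 4α-methyl group. The 8α-OH/C17-H pair goes back to an 8α,17-epoxide and the 14-OH/C13=C16 pair to a 13,14-epoxide, which leaves larixol.
- Forward: no carbocycle is built, since larixol supplies rings A and B and C1–C20. Its vinyl carbinol is transposed to the 13E allylic alcohol and epoxidized, C8=C17 is epoxidized, the tetrahydrofuran ring O6–C18 is closed and oxidized to the lactone, the side-chain epoxide is isomerized to the 13(16)-en-14-ol, LiAlH4 opens lactone and spiro-epoxide, and the butenolide is joined last at C15.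
- Enabling feature: on the trans-fused rings A and B the equatorial 6α-oxygen on C6 (ring B) and the equatorial 4α-methyl carbon C18 on C4 (ring A) are peri to each other across the ring-fusion carbon C5. O6, C6, C5, C4, C18 and one hydrogen of C18 can therefore form the six-membered array of a 1,5-hydrogen shift, while C19 and C20 are axial on the β face.
- Stereochemistry: C5, C6, C9 and C10 come from larixol; C4 from the site of hydrogen abstraction; C8 from α-face epoxidation; C14 from D-(−)-diethyl tartrate; C15 and C5′ from a chelation-controlled vinylogous Mukaiyama aldol addition.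

Key step: step 7

Remarks: labdane numbering is used; C18 is the 4α carbon and C19 the 4β methyl group. Larixol and 4-methylfuran-2(5H)-one are taken as purchased. It is assumed that the 13Z isomer formed beside 3 can be removed by chromatography at the stage of diol 4.

Step 1
Reactants: 1 larixol, (13S)-labda-8(17),14-diene-6α,13-diol
Product: 2 larixol 6α,13-diacetate
Conditions: AcCl, PhNMe2, CH2Cl2, 0 to 25 °C
Reagents that add atoms: acetyl chloride, CC(=O)Cl
Why: Acetyl chloride buffered by N,N-dimethylaniline esterifies the secondary 6α-hydroxyl and also the tertiary allylic 13-hydroxyl (acylation) without ionizing the latter; no stereocenter is affected.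

Step 2
Reactants: 2 larixol 6α,13-diacetate
Product: 3 (13E)-labda-8(17),13-diene-6α,15-diyl diacetate
Conditions: PdCl2(MeCN)2 (5 mol %), THF, 25 °C
Reagents that add atoms: none
Why: Divalent palladium catalyses the cyclization-induced [3,3] transposition of the tertiary allylic acetate (allylic ester rearrangement), which should move the ester to primary C15 and give the trisubstituted 13E double bond as the major geometric isomer; the C13 stereocenter is given up on purpose.

Step 3
Reactants: 3 (13E)-labda-8(17),13-diene-6α,15-diyl diacetate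
Product: 4 (13E)-labda-8(17),13-diene-6α,15-diol
Conditions: KOH, MeOH–H2O, 60 °C
Reagents that add atoms: none
Why: Saponification frees both hydroxyl groups, the hindered 6α-acetate needing the warm hydroxide; the minor 13Z isomer is removed by chromatography at this stage.

Step 4
Reactants: 4 (13E)-labda-8(17),13-diene-6α,15-diol
Product: 5 (13R,14R)-13,14-epoxylabd-8(17)-ene-6α,15-diol
Conditions: Ti(OiPr)4 (10 mol %), D-(−)-diethyl tartrate (12 mol %), t-BuOOH, 4 Å molecular sieves, CH2Cl2, −20 °C
Reagents that add atoms: tert-butyl hydroperoxide, CC(C)(C)OO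
Why: Katsuki–Sharpless asymmetric epoxidation: the titanium tartrate complex binds the primary allylic alcohol and, with the D-(−)-tartrate, delivers oxygen to the face of the 13E double bond that gives the (13R,14R)-epoxide (reagent control, setting C14), while the exocyclic C8=C17 bond, only homoallylic to the 6α-hydroxyl, should not be epoxidized at −20 °C.

Step 5
Reactants: 5 (13R,14R)-13,14-epoxylabd-8(17)-ene-6α,15-diol
Product: 6 (13R,14R)-13,14-epoxy-6α-hydroxylabd-8(17)-en-15-yl acetate
Conditions: AcCl, 2,4,6-collidine, CH2Cl2, −78 °C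
Reagents that add atoms: acetyl chloride, CC(=O)Cl
Why: Kinetic acylation at low temperature selects the unhindered primary 15-hydroxyl over the secondary 6α-hydroxyl, which is flanked by C18 and must stay free for step 7.

Step 6
Reactants: 6 (13R,14R)-13,14-epoxy-6α-hydroxylabd-8(17)-en-15-yl acetate
Product: 7 (13R,14R)-8α,17:13,14-diepoxy-6α-hydroxylabdan-15-yl acetate
Conditions: mCPBA, NaHCO3, CH2Cl2, 0 °C
Reagents that add atoms: 3-chloroperbenzoic acid, O=C(OO)c1cccc(Cl)c1
Why: Prilezhaev epoxidation of the exocyclic double bond should occur from the α face, because the β face is screened by the axial C10 methyl group (C20) and the C9 side chain and the 6α-hydroxyl can guide the peracid on the α face by hydrogen bonding; this sets C8 with its oxygen 8α.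

Step 7
Reactants: 7 (13R,14R)-8α,17:13,14-diepoxy-6α-hydroxylabdan-15-yl acetate
Product: 10 (13R,14R)-6α,18:8α,17:13,14-triepoxylabdan-15-yl acetate, via 6α-hypoiodite 8 (not isolated), via 18-iodo-6α-alcohol 9 (not isolated)
Conditions: PhI(OAc)2, I2, cyclohexane–CH2Cl2, visible light (tungsten lamp), 25 °C
Reagents that add atoms: none
Why: PhI(OAc)2 and I2 give acetyl hypoiodite, which converts the 6α-hydroxyl into hypoiodite 8; visible light cleaves the O–I bond, and the 6α-alkoxy radical takes a hydrogen atom from C18 through a six-membered chair-like transition state (1,5-hydrogen atom transfer). The C18 radical is trapped by iodine to give iodide 9, and O6 then displaces iodide from C18 in a 5-exo-tet closure that forms the tetrahydrofuran ring O6–C6–C5–C4–C18. The closest known reaction type is the hypoiodite reaction of rigid polycyclic alcohols, by which 6β-hydroxy steroids are converted into 6β,19-ethers, also at a neopentyl carbon. C4 becomes stereogenic only through the choice between its two methyl groups, and the substrate fixes that choice: the equatorial C6–O and C4–C18 bonds are peri across C5, whereas the axial 4β-methyl (C19) and the C10 methyl (C20) lie on the opposite face, so the oxygen-bearing carbon ends up 4α. The step needs site selectivity for C18 and tolerance of the other functions; the first is secured by this geometry, the second by the absence of any other free hydroxyl group or alkene, both alkenes being stored as epoxides and O15 as an acetate. Fragmentation of the alkoxy radical is not expected to compete, since cleavage of C5–C6 or C6–C7 would give only an unstabilized secondary or primary radical.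

Step 8
Reactants: 10 (13R,14R)-6α,18:8α,17:13,14-triepoxylabdan-15-yl acetate
Product: 11 (13R,14R)-15-acetoxy-8α,17:13,14-diepoxylabdan-18,6α-olide
Conditions: RuCl3·xH2O (cat.), NaIO4, CCl4–MeCN–pH 7 phosphate buffer, 25 °C
Reagents that add atoms: sodium periodate (oxygen delivered through RuO4), [Na+].[O-]I(=O)(=O)=O
Why: RuO4 formed in the flask oxidizes the ether methylene C18 to the carbonyl (oxidation of a cyclic ether to a lactone), the other ether α-position being a methine whose axial hydrogen is screened by the axial C19 and C20 methyl groups; epoxides and esters are inert to this oxidant.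

Step 9
Reactants: 11 (13R,14R)-15-acetoxy-8α,17:13,14-diepoxylabdan-18,6α-olide
Product: 12 (13R,14R)-8α,17:13,14-diepoxy-15-hydroxylabdan-18,6α-olide
Conditions: K2CO3 (cat.), MeOH, 0 °C
Reagents that add atoms: none
Why: Carbonate-catalysed methanolysis (transesterification) cleaves the unhindered primary acetate, while the lactone carbonyl on the quaternary C4 is neopentyl-like and the epoxides are stable to the mild base.

Step 10
Reactants: 12 (13R,14R)-8α,17:13,14-diepoxy-15-hydroxylabdan-18,6α-olide
Product: 13 (14S)-8α,17-epoxy-14,15-dihydroxylabd-13(16)-en-18,6α-olide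
Conditions: Ti(OiPr)4 (1.5 equiv), CH2Cl2, 25 °C
Reagents that add atoms: none
Why: Hydroxyl-directed epoxy alcohol rearrangement: Ti(OiPr)4 binds the C15 hydroxyl and activates the neighbouring epoxide, whose C13–O bond ionizes while an isopropoxide ligand removes a proton from the C16 methyl group, cis to C15 in the E-derived epoxide, to give the 13(16)-ene; the C14–O bond is untouched, so the carbinol keeps the configuration set in step 4 (14R becomes 14S only through a change of ligand priorities), and the 8α,17-epoxide, which has no neighbouring hydroxyl, should be left alone.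

Step 11
Reactants: 13 (14S)-8α,17-epoxy-14,15-dihydroxylabd-13(16)-en-18,6α-olide
Product: 14 (14S)-labd-13(16)-ene-6α,8α,14,15,18-pentaol
Conditions: LiAlH4, THF, 0 °C to reflux
Reagents that add atoms: none
Why: Hydride reduces the lactone to the 6α,18-diol and opens the 8α,17-epoxide at its unhindered methylene carbon C17 (epoxide reduction), so the C8–O bond and the 8α configuration are retained and C17 becomes the 8β-methyl group; the allylic diol is not reduced.

Step 12
Reactants: 14 (14S)-labd-13(16)-ene-6α,8α,14,15,18-pentaol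
Product: 15 (14S)-14,15-O-(4-methoxybenzylidene)labd-13(16)-ene-6α,8α,14,15,18-pentaol (both epimers at the acetal carbon)
Conditions: 4-MeOC6H4CH(OMe)2 (1.1 equiv), PPTS (cat.), CH2Cl2, 25 °C
Reagents that add atoms: 4-methoxybenzaldehyde dimethyl acetal, COC(OC)c1ccc(OC)cc1
Why: Acid-catalysed transacetalization engages the terminal 1,2-diol as a five-membered dioxolane, since the 6α,18-diol would need a seven-membered ring and the diequatorial 6α- and 8α-hydroxyls cannot be bridged; the configuration at the acetal carbon is of no consequence.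

Step 13
Reactants: 15 (14S)-14,15-O-(4-methoxybenzylidene)labd-13(16)-ene-6α,8α,14,15,18-pentaol
Product: 16 6α,18-bis(triethylsilyl) ether of 15
Conditions: Et3SiCl (excess), imidazole, DMAP (cat.), DMF, 25 to 40 °C
Reagents that add atoms: chlorotriethylsilane, CC[Si](Cl)(CC)CC
Why: Silylation protects the primary 18-hydroxyl and, with excess reagent, the secondary 6α-hydroxyl, while the tertiary 8α-hydroxyl is too hindered to react under these conditions.

Step 14
Reactants: 16 6α,18-bis(triethylsilyl) ether of 15
Product: 17 (14S)-14-(4-methoxybenzyloxy)-6α,18-bis(triethylsilyloxy)labd-13(16)-ene-8α,15-diol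
Conditions: i-Bu2AlH, CH2Cl2, −78 to 0 °C
Reagents that add atoms: none
Why: Reductive opening of the 4-methoxybenzylidene acetal: the aluminium hydride coordinates the less hindered primary O15 and delivers hydride to the acetal carbon, which leaves the 4-methoxybenzyl ether on the secondary O14 and frees the C15 hydroxyl; silyl ethers are stable.

Step 15
Reactants: 17 (14S)-14-(4-methoxybenzyloxy)-6α,18-bis(triethylsilyloxy)labd-13(16)-ene-8α,15-diol
Product: 18 (14S)-8α-hydroxy-14-(4-methoxybenzyloxy)-6α,18-bis(triethylsilyloxy)labd-13(16)-en-15-al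
Conditions: Dess–Martin periodinane, NaHCO3, CH2Cl2, 0 °C
Reagents that add atoms: none
Why: Dess–Martin oxidation under bicarbonate buffering converts the primary alcohol into the aldehyde without acid or base strong enough to epimerize C14 or to move the 13(16) double bond into conjugation; the tertiary 8α-hydroxyl cannot be oxidized, and the aldehyde is used at once.

Step 16
Reactants: 19 4-methylfuran-2(5H)-one
Product: 20 tert-butyldimethyl[(4-methylfuran-2-yl)oxy]silane
Conditions: t-BuMe2SiOTf, Et3N, CH2Cl2, 0 °C
Reagents that add atoms: tert-butyldimethylsilyl trifluoromethanesulfonate, CC(C)(C)[Si](C)(C)OS(=O)(=O)C(F)(F)F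
Why: Soft enolization of the butenolide with the silyl triflate and triethylamine gives the aromatic 2-silyloxyfuran (silyl dienol ether formation).

Step 17
Reactants: 18 (14S)-8α-hydroxy-14-(4-methoxybenzyloxy)-6α,18-bis(triethylsilyloxy)labd-13(16)-en-15-al; 20 tert-butyldimethyl[(4-methylfuran-2-yl)oxy]silane
Product: 21 (5R)-5-[(14S,15R)-8α,15-dihydroxy-14-(4-methoxybenzyloxy)-6α,18-bis(triethylsilyloxy)labd-13(16)-en-15-yl]-4-methylfuran-2(5H)-one
Conditions: MgBr2·OEt2 (3 equiv), CH2Cl2, −78 to −40 °C
Reagents that add atoms: none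
Why: Vinylogous Mukaiyama aldol addition under chelation control: MgBr2 bridges the aldehyde oxygen and the oxygen of the 14-O-(4-methoxybenzyl) ether, C5 of the silyloxyfuran attacks the face of the chelate opposite to the C13 substituent (Cram chelate model, 14,15-syn, hence 15R), and the open transition state usual for 2-silyloxyfurans should place the new C5′–O bond syn to the C15 hydroxyl (5′R).

Step 18
Reactants: 21 (5R)-5-[(14S,15R)-8α,15-dihydroxy-14-(4-methoxybenzyloxy)-6α,18-bis(triethylsilyloxy)labd-13(16)-en-15-yl]-4-methylfuran-2(5H)-one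
Product: 22 6α,18-bis(triethylsilyl) ether of the target
Conditions: DDQ, CH2Cl2–pH 7 buffer, 0 °C
Reagents that add atoms: none
Why: Oxidative cleavage of the 4-methoxybenzyl ether by DDQ in the presence of water frees the 14-hydroxyl; the silyl ethers, the butenolide and the 1,1-disubstituted double bond are inert.

Step 19
Reactants: 22 6α,18-bis(triethylsilyl) ether of the target
Product: 23 CNP0301623.1, (5R)-5-[(14S,15R)-6α,8α,14,15,18-pentahydroxylabd-13(16)-en-15-yl]-4-methylfuran-2(5H)-one
Conditions: HF·pyridine, pyridine, THF, 0 to 25 °C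
Reagents that add atoms: none
Why: Desilylation with buffered HF·pyridine removes both triethylsilyl ethers without base, so the base-sensitive C5′ stereocenter of the butenolide and the tertiary and allylic alcohols are preserved.

**Compound list**

1 | larixol, (13S)-labda-8(17),14-diene-6α,13-diol | C=C[C@@](C)(O)CC[C@@H]1[C@@]2(C)CCCC(C)(C)[C@@H]2[C@@H](O)CC1=C | starting material
2 | larixol 6α,13-diacetate | C=C[C@@](C)(OC(C)=O)CC[C@@H]1[C@@]2(C)CCCC(C)(C)[C@@H]2[C@@H](OC(C)=O)CC1=C | intermediate
3 | (13E)-labda-8(17),13-diene-6α,15-diyl diacetate | CC(=O)OC/C=C(\C)CC[C@@H]1[C@@]2(C)CCCC(C)(C)[C@@H]2[C@@H](OC(C)=O)CC1=C | intermediate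
4 | (13E)-labda-8(17),13-diene-6α,15-diol | OC/C=C(\C)CC[C@@H]1[C@@]2(C)CCCC(C)(C)[C@@H]2[C@@H](O)CC1=C | intermediate
5 | (13R,14R)-13,14-epoxylabd-8(17)-ene-6α,15-diol | C[C@]2(CC[C@@H]1[C@@]3(C)CCCC(C)(C)[C@@H]3[C@@H](O)CC1=C)O[C@@H]2CO | intermediate
6 | (13R,14R)-13,14-epoxy-6α-hydroxylabd-8(17)-en-15-yl acetate | C[C@]2(CC[C@@H]1[C@@]3(C)CCCC(C)(C)[C@@H]3[C@@H](O)CC1=C)O[C@@H]2COC(C)=O | intermediate
7 | (13R,14R)-8α,17:13,14-diepoxy-6α-hydroxylabdan-15-yl acetate | C[C@]2(CC[C@@H]1[C@@]3(C)CCCC(C)(C)[C@@H]3[C@@H](O)C[C@]14CO4)O[C@@H]2COC(C)=O | intermediate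
8 | (13R,14R)-8α,17:13,14-diepoxy-6α-(iodooxy)labdan-15-yl acetate (6α-hypoiodite) | C[C@]2(CC[C@@H]1[C@@]3(C)CCCC(C)(C)[C@@H]3[C@@H](OI)C[C@]14CO4)O[C@@H]2COC(C)=O | intermediate
9 | (13R,14R)-8α,17:13,14-diepoxy-6α-hydroxy-18-iodolabdan-15-yl acetate | C[C@]2(CC[C@@H]1[C@@]3(C)CCC[C@](CI)(C)[C@@H]3[C@@H](O)C[C@]14CO4)O[C@@H]2COC(C)=O | intermediate
10 | (13R,14R)-6α,18:8α,17:13,14-triepoxylabdan-15-yl acetate | C[C@]2(CC[C@@H]1[C@@]3(C)CCC[C@]5(C)[C@@H]3[C@@H](OC5)C[C@]14CO4)O[C@@H]2COC(C)=O | intermediate
11 | (13R,14R)-15-acetoxy-8α,17:13,14-diepoxylabdan-18,6α-olide | C[C@]2(CC[C@@H]1[C@@]3(C)CCC[C@]5(C)[C@@H]3[C@@H](OC5=O)C[C@]14CO4)O[C@@H]2COC(C)=O | intermediate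
12 | (13R,14R)-8α,17:13,14-diepoxy-15-hydroxylabdan-18,6α-olide | C[C@]2(CC[C@@H]1[C@@]3(C)CCC[C@]5(C)[C@@H]3[C@@H](OC5=O)C[C@]14CO4)O[C@@H]2CO | intermediate
13 | (14S)-8α,17-epoxy-14,15-dihydroxylabd-13(16)-en-18,6α-olide | C=C(CC[C@@H]1[C@@]3(C)CCC[C@]5(C)[C@@H]3[C@@H](OC5=O)C[C@]14CO4)[C@H](O)CO | intermediate
14 | (14S)-labd-13(16)-ene-6α,8α,14,15,18-pentaol | C=C(CC[C@@H]1[C@@]2(C)CCC[C@@](C)(CO)[C@@H]2[C@@H](O)C[C@@]1(C)O)[C@H](O)CO | intermediate
15 | (14S)-14,15-O-(4-methoxybenzylidene)labd-13(16)-ene-6α,8α,14,15,18-pentaol (both epimers at the acetal carbon) | C=C(CC[C@@H]1[C@@]2(C)CCC[C@@](C)(CO)[C@@H]2[C@@H](O)C[C@@]1(C)O)[C@H]3COC(c4ccc(OC)cc4)O3 | intermediate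
16 | 6α,18-bis(triethylsilyl) ether of 15 | C=C(CC[C@@H]1[C@@]2(C)CCC[C@@](C)(CO[Si](CC)(CC)CC)[C@@H]2[C@@H](O[Si](CC)(CC)CC)C[C@@]1(C)O)[C@H]3COC(c4ccc(OC)cc4)O3 | intermediate
17 | (14S)-14-(4-methoxybenzyloxy)-6α,18-bis(triethylsilyloxy)labd-13(16)-ene-8α,15-diol | C=C(CC[C@@H]1[C@@]2(C)CCC[C@@](C)(CO[Si](CC)(CC)CC)[C@@H]2[C@@H](O[Si](CC)(CC)CC)C[C@@]1(C)O)[C@H](OCc3ccc(OC)cc3)CO | intermediate
18 | (14S)-8α-hydroxy-14-(4-methoxybenzyloxy)-6α,18-bis(triethylsilyloxy)labd-13(16)-en-15-al | C=C(CC[C@@H]1[C@@]2(C)CCC[C@@](C)(CO[Si](CC)(CC)CC)[C@@H]2[C@@H](O[Si](CC)(CC)CC)C[C@@]1(C)O)[C@H](OCc3ccc(OC)cc3)C=O | intermediate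
19 | 4-methylfuran-2(5H)-one | CC1=CC(=O)OC1 | starting material
20 | tert-butyldimethyl[(4-methylfuran-2-yl)oxy]silane | Cc1coc(O[Si](C)(C)C(C)(C)C)c1 | intermediate
21 | (5R)-5-[(14S,15R)-8α,15-dihydroxy-14-(4-methoxybenzyloxy)-6α,18-bis(triethylsilyloxy)labd-13(16)-en-15-yl]-4-methylfuran-2(5H)-one | C=C(CC[C@@H]1[C@@]2(C)CCC[C@@](C)(CO[Si](CC)(CC)CC)[C@@H]2[C@@H](O[Si](CC)(CC)CC)C[C@@]1(C)O)[C@H](OCc3ccc(OC)cc3)[C@@H](O)[C@@H]3OC(=O)C=C3C | intermediate
22 | 6α,18-bis(triethylsilyl) ether of the target | C=C(CC[C@@H]1[C@@]2(C)CCC[C@@](C)(CO[Si](CC)(CC)CC)[C@@H]2[C@@H](O[Si](CC)(CC)CC)C[C@@]1(C)O)[C@H](O)[C@@H](O)[C@@H]3OC(=O)C=C3C | intermediate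
23 | CNP0301623.1 | C=C(CC[C@@H]1[C@@]2(C)CCC[C@@](C)(CO)[C@@H]2[C@@H](O)C[C@@]1(C)O)[C@H](O)[C@@H](O)[C@@H]1OC(=O)C=C1C | target

**Step count**

Total: 19 steps. Longest linear sequence: 18 steps (steps 1–15 and 17–19, from larixol); step 16 is a one-step side branch.

**Steps most likely to fail**

Step 7. The two epoxides may be opened by the iodine electrophiles and by the acetic acid that the reaction releases, and closure at the neopentyl C18 may be slow enough for a second hydrogen abstraction at that carbon. The fallback is a Barton nitrite photolysis and sets out from 7. NOCl in pyridine at −20 °C should give the 6α-nitrite F1. Irradiation (mercury lamp, Pyrex filter, benzene, 20 °C) generates the same alkoxy radical without any halogen, and nitric oxide recombines at C18 to give the 18-nitroso compound F2, which tautomerizes on warming in 2-propanol to the 18-oxime F3. Oxime exchange with aqueous glyoxylic acid and NaOAc frees the C18 aldehyde in its cyclic form, the 6α,18-lactol F4. Ag2CO3 on Celite in refluxing benzene oxidizes the lactol to lactone 11, where the route is rejoined, so step 8 is bypassed as well.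

Step 17. Chelation may be incomplete, so that the furan attacks the other face of the aldehyde; the simple diastereoselection at C5′ may be low; and the 13(16) double bond of aldehyde 18 may migrate into conjugation.

Step 2. The palladium-mediated equilibration may leave a large share of the 13Z acetate and may move the 8(17) double bond into ring B; Z material would later be epoxidized and isomerized to a 12-ene instead of the 13(16)-ene. The fallback rebuilds the double bond by olefination and sets out from 1. KMnO4 (MgSO4, acetone, 0 °C) degrades the vinyl carbinol to the methyl ketone F5. A Horner–Wadsworth–Emmons reaction with triethyl phosphonoacetate and NaH (THF, 0 to 25 °C) should give mainly the E-enoate F6, which is purified from its Z isomer. i-Bu2AlH (CH2Cl2, −78 °C) reduces the ester to diol 4, where the route is rejoined in place of steps 1–3.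

**Further compounds**

F1 | step 7 | (13R,14R)-8α,17:13,14-diepoxy-6α-(nitrosooxy)labdan-15-yl acetate | C[C@]2(CC[C@@H]1[C@@]3(C)CCCC(C)(C)[C@@H]3[C@@H](ON=O)C[C@]14CO4)O[C@@H]2COC(C)=O
F2 | step 7 | (13R,14R)-8α,17:13,14-diepoxy-6α-hydroxy-18-nitrosolabdan-15-yl acetate | C[C@]2(CC[C@@H]1[C@@]3(C)CCC[C@](CN=O)(C)[C@@H]3[C@@H](O)C[C@]14CO4)O[C@@H]2COC(C)=O
F3 | step 7 | (13R,14R)-8α,17:13,14-diepoxy-6α-hydroxy-18-(hydroxyimino)labdan-15-yl acetate | C[C@]2(CC[C@@H]1[C@@]3(C)CCC[C@](C=NO)(C)[C@@H]3[C@@H](O)C[C@]14CO4)O[C@@H]2COC(C)=O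
F4 | step 7 | (13R,14R)-6α,18:8α,17:13,14-triepoxy-18-hydroxylabdan-15-yl acetate (lactol, both epimers at C18) | C[C@]2(CC[C@@H]1[C@@]3(C)CCC[C@]5(C)[C@@H]3[C@@H](OC5O)C[C@]14CO4)O[C@@H]2COC(C)=O
F5 | step 2 | 6α-hydroxy-14,15-dinorlabd-8(17)-en-13-one | CC(=O)CC[C@@H]1[C@@]2(C)CCCC(C)(C)[C@@H]2[C@@H](O)CC1=C
F6 | step 2 | ethyl (13E)-6α-hydroxylabda-8(17),13-dien-15-oate | CCOC(=O)/C=C(\C)CC[C@@H]1[C@@]2(C)CCCC(C)(C)[C@@H]2[C@@H](O)CC1=C
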